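## Analysis of the target

The target 34 is a proanthocyanidin-type dimer of two flavan-3-ol units, each a chroman (benzene ring A fused to the oxygen ring C) that carries a 3,4,5-trihydroxyphenyl ring B at C2. The units are joined by one C–C bond from C4 of the upper unit to C6' of the lower unit, and O3 of the upper unit carries a galloyl ester. The upper ring C holds three contiguous stereocentres, C2 (R), C3 (R) and C4 (S): ring B and the ester oxygen are cis, the ester oxygen and the lower-unit aryl group are trans. The lower unit has C2' (R) and C3' (S) in the 2,3-trans arrangement of (+)-gallocatechin 1 with a free C3' hydroxyl, so this half can be taken from nature unchanged. Thirteen phenolic hydroxyls make the free compound sensitive to air and base, the interflavan bond and the benzylic C2–O bonds ionise in hot acid, and the ester excludes strong nucleophiles late in the route. The hard points are the position of the link (C6', not the more reactive C8'), the cis/trans triad around a C4 that carries two ortho-disubstituted aryl groups, and freeing O3 alone among the twelve hydroxyls of the dimer core. The route rests on C4, C3 and C2 of the upper ring C being three neighbouring CH carbons, each flanked by an aryl group or an oxygen, the pattern left by successive one-carbon insertions into a carbon–boron bond; the last insertion puts C2 between C3 and boron and brings in ring B.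

## Retrosynthetic reasoning

**Benzyl ethers (34 from 33).** No skeletal bond is cut. All fourteen hydroxyls are masked as benzyl ethers so that one neutral hydrogenolysis ends the synthesis and the free polyphenol never meets base, acid or oxidant.

**Ester C–O (33 from 31 and 32).** The galloyl C–O bond is cut so that the ester is absent during every organometallic step. The forward reaction has to acylate one hindered secondary hydroxyl, the only free one in 31.

**O3 ether (31 from 30).** O3 is carried as a 4-methoxybenzyl ether, the only benzyl-type ether in 30 that ionises in mild acid. Acid is chosen over a quinone oxidant because benzylated flavans are oxidised by quinones at the C4 methylene, which the lower unit of 30 still has.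

**O1–C8a (30 from 29).** Ring C of the upper unit is opened at the aryl–oxygen bond, not at O1–C2. The forward closure then joins the C2 alkoxide of 29 to the ring A chloride without touching any bond at C2, so the configuration made in the open chain is kept. All three stereocentres are fixed before the ring exists.

**C2–O from C2–B (29 from 28).** The C2 hydroxyl is traced to a boronic ester. Oxidation goes with retention, so boron is a placeholder for the ring oxygen.

**C2–C3 and C2–aryl (28 from 20, 24 and 23).** C2 is removed as a one-carbon unit that comes from 24 through carbenoid 25; ring B comes from 23 through Grignard reagent 27. The cut is made here because C2 is a CH bound to carbon, aryl and a heteroatom, which is what carbenoid insertion into C–B followed by displacement of chloride delivers. Both bonds form under control of diol 10 on boron, not under control of the crowded substrate. The forward reaction has to choose one of two enantiotopic chlorides and then arylate with inversion.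

**C3–C4 and C3–O (20 from 16 and 17).** The same operation one carbon earlier: the carbon of 17 is inserted into the C4–B bond of 16 through the bromine carbenoid 18, and the halide of 19 is displaced by the oxygen nucleophile that becomes the 4-methoxybenzyl ether. The bromine carbenoid is chosen here because it can be generated at −78 °C in the presence of the hindered boronic ester, and because the α-bromide is displaced by an alkoxide more readily than the α-chloride.

**C4 (16 from 15, and 15 from 11, 12 and 14).** Both aryl–C4 bonds are made on the dichloromethyl carbon of 11. The order is fixed by stereochemistry: with the lower unit entering first (as 12, from 5) and the ring A aryl second (as 14, from 8), the same enantiomer of diol 10 gives the required sense at C4, C3 and C2. The bromine at C8' is removed (16 from 15) before the later palladium step, where an aryl bromide would compete with the ring A chloride.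

**Lower unit (5 from 4, 3, 2 and 1).** The lower unit is taken whole from 1 with both stereocentres. Electrophiles attack C8 of benzylated flavans first, so C8 is blocked with bromine (4) and iodine is then placed at C6 (5). Selective iodine–magnesium exchange puts the metal at C6.

**Small fragments.** 8 comes from 6 through 7, 23 from 21 through 22, and 11 from 9 and 10 by ester exchange.

## Alternatives that were turned down

**Alternative 1:** The disconnection is O1'–C2' of the lower ring C. In the forward step the epoxy phenol A2, with the galloylated upper unit complete and the lower unit still an open 2-(3-aryl-2,3-epoxypropyl)phenol, would be treated with a catalytic sulfonic acid. Its one free phenol, para to the interflavan carbon, would open the epoxide at the benzylic carbon in a 6-endo closure to give A1.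
- For: anti opening of a trans epoxide gives the 2,3-trans lower unit stereospecifically, ring B activates the benzylic carbon for the 6-endo mode, the C3' hydroxyl appears unprotected, and no organometallic step has to work next to the crowded C4. On that last point it is stronger than the chosen route.
- Against: the regiochemical problem only moves into A2. The phenol para to the interflavan carbon must be free while the phenol ortho to it is protected, on a phloroglucinol ring with little intrinsic bias. The acid step is run on a molecule that already holds the ester and the acid-labile interflavan bond. The upper stereotriad, the real difficulty, is left unsolved.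
- Comparison: it rebuilds a ring that 1 supplies ready-made and costs many more steps. The chosen route uses 1 intact and spends its steps on the triad.

**Alternative 2:** The disconnection runs through three C–C bonds of the lower ring A. In the forward step diazoketone A5 and the C4-alkynylated upper flavan A4 would be irradiated and then heated. A photochemical Wolff rearrangement and a thermal pericyclic cascade would build the lower ring A around the alkyne and give A3.
- For: the link position is fixed by construction, because the new ring grows on the alkyne carbon bound to C4. This is stronger than the chosen route, which needs a blocking bromine to reach C6'. The 5'- and 7'-oxygens also come out differentiated.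
- Against: A4 already needs the complete upper triad plus a 3,4-trans alkynylation at C4. A5 has to be made from scratch with two stereocentres that 1 provides for nothing. The cycloaddition partner is a siloxyalkyne on a crowded secondary carbon. The diazo compound, photolysis and heating on a late intermediate, and three kinds of protecting group, all add length.
- Comparison: both halves are de novo syntheses. The chosen route pays two cheap halogenations for the regiochemistry and keeps the lower unit natural.

**Alternative 3:** The disconnection is O1–C8a of the upper ring C only. In the forward step the open-chain chloro alcohol A7 would be cyclised with Pd(OAc)2, a bulky di-tert-butylbiarylphosphine and Cs2CO3 to give A6.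
- For: the closure is stereoretentive and is the same reaction the chosen route uses in step 15. The silyl ether at O3 comes off with fluoride, which is cleaner than the acid cleavage of the 4-methoxybenzyl ether of 30; on this point the alternative is stronger.
- Against: as a strategy it does not say how the three contiguous centres of A7 are assembled. The obvious routes set C2 and C3 by dihydroxylation or aldol chemistry and leave C4, a methine with two similar, bulky aryl groups, to substrate control.
- Comparison: the chosen route contains this closure and adds a defined, auxiliary-controlled way to every centre of its precursor. The price is an ether at O3 that the alkoxide displacement can install, which a silyl group is not.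

Key step: step 13

## Remarks

- Flavan numbering (C2, C3, C4, C4a, C8a) is used for the open-chain intermediates; primed numbers belong to the lower unit.
- Assumption on stereochemistry: boronic esters of (S,S)-diol 10 are taken to give, on insertion of a dihalomethyl carbenoid with ZnCl2, the α-halo boronic ester that is R when the ranking is halogen > C > B > H, the usual sense for C2-symmetric diols of this type. All three insertions (13, 19 and 26) are drawn on that basis.
- The descriptor at C4 is R in the benzylated ring-closed compounds 30, 31 and 33 and S in 34 for the same spatial arrangement, because the ranking of the two aryl groups changes on debenzylation.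

## Route

Step 1
Reactants: 1 (+)-gallocatechin
Product: 2 (2R,3S)-5,7-bis(benzyloxy)-2-[3,4,5-tris(benzyloxy)phenyl]chroman-3-ol (penta-O-benzyl gallocatechin)
Conditions: BnBr (5.5 equiv), K2CO3, DMF, 0 °C → rt, argon
Reagents that add atoms: benzyl bromide, BrCc1ccccc1
Why: Williamson etherification; K2CO3 ionises only the five phenols, so the C3 alcohol stays free, and the mild base at low temperature avoids ring-opening epimerisation at C2.

Step 2
Reactants: 2 penta-O-benzyl gallocatechin
Product: 3 (2R,3S)-3,5,7-tris(benzyloxy)-2-[3,4,5-tris(benzyloxy)phenyl]chromane (hexa-O-benzyl gallocatechin)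
Conditions: NaH, BnBr, Bu4NI (cat.), DMF, 0 °C → rt
Reagents that add atoms: benzyl bromide, BrCc1ccccc1
Why: Williamson etherification of the remaining secondary alcohol after deprotonation with NaH; with all phenols capped there is no pathway for epimerisation.

Step 3
Reactants: 3 hexa-O-benzyl gallocatechin
Product: 4 8-bromo hexa-O-benzyl gallocatechin
Conditions: NBS (1.0 equiv), CH2Cl2, −20 → 0 °C
Reagents that add atoms: N-bromosuccinimide, O=C1CCC(=O)N1Br
Why: Electrophilic aromatic bromination; the phloroglucinol-type ring A is far more electron-rich than ring B, and C8 (one flanking benzyloxy group and the ring oxygen) is less hindered than C6 (two flanking benzyloxy groups), so one equivalent should give the 8-bromide.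

Step 4
Reactants: 4 8-bromo hexa-O-benzyl gallocatechin
Product: 5 8-bromo-6-iodo hexa-O-benzyl gallocatechin
Conditions: NIS (1.2 equiv), CF3CO2H (cat.), CH2Cl2/MeCN, 0 °C → rt, dark
Reagents that add atoms: N-iodosuccinimide, O=C1CCC(=O)N1I
Why: Electrophilic aromatic iodination of the only activated ring A position left, C6, with the C8 bromine as blocking group; the iodine marks the carbon that will carry the metal.

Step 5
Reactants: 6 5-chlororesorcinol
Product: 7 1,3-bis(benzyloxy)-5-chlorobenzene
Conditions: BnBr, K2CO3, DMF, 60 °C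
Reagents that add atoms: benzyl bromide, BrCc1ccccc1
Why: Williamson etherification of both phenols.

Step 6
Reactants: 7 1,3-bis(benzyloxy)-5-chlorobenzene
Product: 8 1,5-bis(benzyloxy)-2-bromo-3-chlorobenzene
Conditions: NBS, MeCN, 0 °C → rt
Reagents that add atoms: N-bromosuccinimide, O=C1CCC(=O)N1Br
Why: Electrophilic bromination para to one benzyloxy group and ortho to the other; the position between the two benzyloxy groups is more hindered, as is usual for 5-substituted resorcinol diethers.

Step 7
Reactants: 9 diisopropyl (dichloromethyl)boronate; 10 (1S,2S)-1,2-dicyclohexylethane-1,2-diol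
Product: 11 (4S,5S)-4,5-dicyclohexyl-2-(dichloromethyl)-1,3,2-dioxaborolane
Conditions: Et2O, rt; then vacuum (removal of iPrOH)
Reagents that add atoms: none
Why: Transesterification of an acyclic boronic ester with a 1,2-diol; formation of the five-membered dioxaborolane and evaporation of propan-2-ol drive it to completion, and no stereocentre is touched.

Step 8
Reactants: 5 8-bromo-6-iodo hexa-O-benzyl gallocatechin; 11 (S,S)-diol (dichloromethyl)boronate; 8 1,5-bis(benzyloxy)-2-bromo-3-chlorobenzene
Product: 15 (S)-configured C4 diarylmethyl boronic ester of diol 10 bearing bromine at C8', via 8-bromo-6-(chloromagnesio) hexa-O-benzyl gallocatechin 12 (not isolated), via benzylic α-chloro boronic ester 13 (not isolated), via ring A Grignard reagent 14 (not isolated)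
Conditions: 5, iPrMgCl·LiCl (1.05 equiv), THF, −30 °C; 11 (0.95 equiv), −78 °C; ZnCl2 (1 equiv), −78 → 0 °C; then 14 (from 8, Mg, LiCl, THF, rt; 3 equiv), −78 °C → rt
Reagents that add atoms: none
Why: Iodine–magnesium exchange is much faster at the aryl iodide than at the aryl bromide, and Grignard reagent 12 adds to boron of 11 to give the tetracoordinate (dichloromethyl)borate of a Matteson homologation, reached here from the side of the carbon nucleophile. ZnCl2 then promotes a 1,2-aryl shift with loss of the chloride selected by the C2-symmetric diol (Matteson-type homologation), giving 13. Grignard reagent 14 adds to boron and migrates to carbon with inversion, which sets C4 and joins both aryl groups without isolating the labile chloride.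

Step 9
Reactants: 15 C4 diarylmethyl boronic ester bearing bromine at C8'
Product: 16 (S)-configured C4 diarylmethyl boronic ester of diol 10
Conditions: Bu3SnH, AIBN (cat.), toluene, 90 °C
Reagents that add atoms: none
Why: Radical-chain hydrodebromination; tin radicals abstract bromine from the aryl bromide but not chlorine from the aryl chloride, and the benzylic C–B bond and the benzyl ethers are inert.

Step 10
Reactants: 16 C4 diarylmethyl boronic ester; 17 dibromomethane
Product: 20 C3 α-(4-methoxybenzyloxy) boronic ester of diol 10 (C3 S; C4 S), via dibromomethyllithium 18 (not isolated), via C3 α-bromo boronic ester 19 (not isolated)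
Conditions: 16, 17 (3 equiv), THF, −78 °C, LiN(iPr)2 (1.5 equiv) added dropwise; ZnCl2 (2 equiv), −78 °C → rt; pentane, filtration of salts; LiOCH2C6H4-4-OMe (from 4-methoxybenzyl alcohol, n-BuLi), THF/DMSO, 0 °C → rt
Reagents that add atoms: 4-methoxybenzyl alcohol (as its lithium alkoxide), COc1ccc(CO)cc1
Why: Matteson homologation with the bromine carbenoid; LiN(iPr)2 deprotonates 17 in the presence of 16, so 18 is captured by boron as it forms, and ZnCl2-assisted 1,2-migration of C4 (with retention) gives bromide 19 with C3 set by the diol. The alkoxide then adds to boron and shifts to carbon with inversion, displacing bromide and giving the C3 ether.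

Step 11
Reactants: 21 5-bromo-1,2,3-trimethoxybenzene
Product: 22 5-bromobenzene-1,2,3-triol
Conditions: BBr3, CH2Cl2, −78 °C → rt; H2O
Reagents that add atoms: none
Why: Lewis-acid cleavage of the three aryl methyl ethers; the aryl bromide is untouched.

Step 12
Reactants: 22 5-bromobenzene-1,2,3-triol
Product: 23 5-bromo-1,2,3-tris(benzyloxy)benzene
Conditions: BnBr, K2CO3, DMF, 60 °C, argon
Reagents that add atoms: benzyl bromide, BrCc1ccccc1
Why: Williamson etherification of the three phenols.

Step 13
Reactants: 20 C3 α-(4-methoxybenzyloxy) boronic ester; 24 dichloromethane; 23 5-bromo-1,2,3-tris(benzyloxy)benzene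
Product: 28 C2 boronic ester of diol 10 bearing the full C2–C3–C4 triad (C2 R; C3 S; C4 S), via dichloromethyllithium 25 (not isolated), via C2 α-chloro boronic ester 26 (not isolated), via ring B Grignard reagent 27 (not isolated)
Conditions: 24, n-BuLi, THF, −100 °C; 20; ZnCl2 (3 equiv), −100 °C → rt; then 27 (from 23, Mg, LiCl, THF, 40 °C; 4 equiv), −78 °C → rt
Reagents that add atoms: none
Why: Carbenoid 25 adds to the trigonal boron of 20 to give a tetracoordinate borate; on warming with ZnCl2, C3 migrates from boron to the dichloromethyl carbon anti to the departing chloride, with retention at C3, which forms the C2–C3 bond and gives chloride 26. Grignard reagent 27 then adds to boron and its aryl group shifts to C2 with inversion, expelling the second chloride and forming the C2–aryl bond. The closest known reaction type is the Matteson homologation of an α-alkoxy boronic ester of a C2-symmetric diol followed by Grignard substitution of the α-chloride. No ring is closed. The new stereocentre C2 is controlled by the diol: in the transition state zinc bridges one dioxaborolane oxygen and the leaving chloride, the (S,S)-diol thereby selects which of the two chlorides leaves (giving R-configured 26), and the invertive aryl shift turns this into the C2 configuration of 28. The step needs carbon migration in preference to migration of a ring oxygen, no epimerisation of 26 by free chloride, and no β-elimination of boron together with the C3 alkoxy group. ZnCl2 speeds carbon migration and binds chloride, and borate formation with the Grignard reagent at −78 °C precedes elimination. The existing centres at C3 and C4 should count for little beside the diol, so the step is reagent-controlled.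

Step 14
Reactants: 28 C2 boronic ester
Product: 29 open-chain C2 alcohol (C2 R; C3 R; C4 S)
Conditions: 30% H2O2, aq NaOH, THF, 0 °C → rt
Reagents that add atoms: hydrogen peroxide, OO
Why: Oxidation of the C–B bond; hydroperoxide adds to boron and C2 migrates from boron to oxygen with retention, which also releases diol 10.

Step 15
Reactants: 29 open-chain C2 alcohol
Product: 30 (2R,3R,4R)-3-O-(4-methoxybenzyl) undeca-O-benzyl 4→6 dimer
Conditions: Pd(OAc)2 (10 mol %), 2-(di-tert-butylphosphino)-1,1'-binaphthyl (12 mol %), Cs2CO3, toluene, 90 °C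
Reagents that add atoms: none
Why: Intramolecular palladium-catalysed aryl etherification (Buchwald–Hartwig-type C–O coupling); zerovalent palladium inserts into the aryl chloride, the C2 alkoxide replaces chloride on divalent palladium, and C–O reductive elimination forms O1–C8a and the six-membered ring C. No bond to C2 is broken, so its configuration is retained, and the bulky electron-rich phosphine favours reductive elimination over β-hydride elimination.

Step 16
Reactants: 30 3-O-(4-methoxybenzyl) undeca-O-benzyl dimer
Product: 31 (2R,3R,4R)-undeca-O-benzyl 4→6 dimer with free C3 hydroxyl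
Conditions: CF3CO2H (10% v/v), 1,3-dimethoxybenzene (5 equiv), CH2Cl2, 0 °C
Reagents that add atoms: none
Why: Acidolysis of the 4-methoxybenzyl ether through its stabilised benzylic cation, which 1,3-dimethoxybenzene captures before it can alkylate the electron-rich rings; plain benzyl ethers do not ionise under these conditions. A quinone oxidant is avoided because it would attack the C4' methylene of the lower unit.

Step 17
Reactants: 31 undeca-O-benzyl dimer with free C3 hydroxyl; 32 3,4,5-tris(benzyloxy)benzoic acid
Product: 33 (2R,3R,4R)-tetradeca-O-benzyl target (3-O-galloyl ester)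
Conditions: EDC·HCl, DMAP, CH2Cl2, rt
Reagents that add atoms: none
Why: Steglich esterification; the O-acylisourea formed from 32 is turned by DMAP into an acylpyridinium ion that acylates the hindered C3 hydroxyl, the only free hydroxyl in 31.

Step 18
Reactants: 33 tetradeca-O-benzyl target
Product: 34 target, (2R,3R,4S)-epigallocatechin 3-O-gallate-(4→6)-(2R,3S)-gallocatechin
Conditions: H2 (1 atm), Pd(OH)2/C, THF/MeOH/H2O, rt
Reagents that add atoms: none
Why: Hydrogenolysis of all fourteen benzyl ethers under neutral conditions; the ester, the cyclic benzylic C2–O bonds and the interflavan bond should not be cleaved at room temperature.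

## Compound list

1 | (+)-gallocatechin, (2R,3S)-2-(3,4,5-trihydroxyphenyl)chromane-3,5,7-triol | O[C@H]1Cc2c(O)cc(O)cc2O[C@@H]1c1cc(O)c(O)c(O)c1 | starting material
2 | (2R,3S)-5,7-bis(benzyloxy)-2-[3,4,5-tris(benzyloxy)phenyl]chroman-3-ol | O[C@H]1Cc2c(OCc9ccccc9)cc(OCc9ccccc9)cc2O[C@@H]1c1cc(OCc9ccccc9)c(OCc9ccccc9)c(OCc9ccccc9)c1 | intermediate
3 | (2R,3S)-3,5,7-tris(benzyloxy)-2-[3,4,5-tris(benzyloxy)phenyl]chromane | C(c9ccccc9)O[C@H]1Cc2c(OCc9ccccc9)cc(OCc9ccccc9)cc2O[C@@H]1c1cc(OCc9ccccc9)c(OCc9ccccc9)c(OCc9ccccc9)c1 | intermediate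
4 | (2R,3S)-8-bromo-3,5,7-tris(benzyloxy)-2-[3,4,5-tris(benzyloxy)phenyl]chromane | C(c9ccccc9)O[C@H]1Cc2c(OCc9ccccc9)cc(OCc9ccccc9)c(Br)c2O[C@@H]1c1cc(OCc9ccccc9)c(OCc9ccccc9)c(OCc9ccccc9)c1 | intermediate
5 | (2R,3S)-8-bromo-6-iodo-3,5,7-tris(benzyloxy)-2-[3,4,5-tris(benzyloxy)phenyl]chromane | C(c9ccccc9)O[C@H]1Cc2c(OCc9ccccc9)c(I)c(OCc9ccccc9)c(Br)c2O[C@@H]1c1cc(OCc9ccccc9)c(OCc9ccccc9)c(OCc9ccccc9)c1 | intermediate
6 | 5-chlororesorcinol | Oc1cc(O)cc(Cl)c1 | starting material
7 | 1,3-bis(benzyloxy)-5-chlorobenzene | Clc1cc(OCc9ccccc9)cc(OCc9ccccc9)c1 | intermediate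
8 | 1,5-bis(benzyloxy)-2-bromo-3-chlorobenzene | Brc1c(Cl)cc(OCc9ccccc9)cc1OCc9ccccc9 | intermediate
9 | diisopropyl (dichloromethyl)boronate | ClC(Cl)B(OC(C)C)OC(C)C | starting material
10 | (1S,2S)-1,2-dicyclohexylethane-1,2-diol | O[C@@H](C1CCCCC1)[C@H](C1CCCCC1)O | starting material
11 | (4S,5S)-4,5-dicyclohexyl-2-(dichloromethyl)-1,3,2-dioxaborolane | ClC(Cl)B1O[C@@H](C2CCCCC2)[C@H](C2CCCCC2)O1 | intermediate
12 | [(2R,3S)-hexa-O-benzyl-8-bromogallocatechin-6-yl]magnesium chloride | C(c9ccccc9)O[C@H]1Cc2c(OCc9ccccc9)c([Mg]Cl)c(OCc9ccccc9)c(Br)c2O[C@@H]1c1cc(OCc9ccccc9)c(OCc9ccccc9)c(OCc9ccccc9)c1 | intermediate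
13 | (4S,5S)-2-[(R)-chloro(hexa-O-benzyl-8-bromogallocatechin-6-yl)methyl]-4,5-dicyclohexyl-1,3,2-dioxaborolane | Cl[C@H](B2O[C@@H](C8CCCCC8)[C@H](C8CCCCC8)O2)c4c(OCc9ccccc9)c(Br)c5c(c4OCc9ccccc9)C[C@H](OCc9ccccc9)[C@@H](c6cc(OCc9ccccc9)c(OCc9ccccc9)c(OCc9ccccc9)c6)O5 | intermediate
14 | [2-chloro-4,6-bis(benzyloxy)phenyl]magnesium bromide | Br[Mg]c1c(Cl)cc(OCc9ccccc9)cc1OCc9ccccc9 | intermediate
15 | (4S,5S)-2-{(S)-(hexa-O-benzyl-8-bromogallocatechin-6-yl)[2-chloro-4,6-bis(benzyloxy)phenyl]methyl}-4,5-dicyclohexyl-1,3,2-dioxaborolane | B2(O[C@@H](C8CCCCC8)[C@H](C8CCCCC8)O2)[C@@H](c4c(OCc9ccccc9)c(Br)c5c(c4OCc9ccccc9)C[C@H](OCc9ccccc9)[C@@H](c6cc(OCc9ccccc9)c(OCc9ccccc9)c(OCc9ccccc9)c6)O5)c3c(Cl)cc(OCc9ccccc9)cc3OCc9ccccc9 | intermediate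
16 | (4S,5S)-2-{(S)-(hexa-O-benzylgallocatechin-6-yl)[2-chloro-4,6-bis(benzyloxy)phenyl]methyl}-4,5-dicyclohexyl-1,3,2-dioxaborolane | B2(O[C@@H](C8CCCCC8)[C@H](C8CCCCC8)O2)[C@@H](c4c(OCc9ccccc9)cc5c(c4OCc9ccccc9)C[C@H](OCc9ccccc9)[C@@H](c6cc(OCc9ccccc9)c(OCc9ccccc9)c(OCc9ccccc9)c6)O5)c3c(Cl)cc(OCc9ccccc9)cc3OCc9ccccc9 | intermediate
17 | dibromomethane | BrCBr | starting material
18 | dibromomethyllithium | [Li]C(Br)Br | intermediate
19 | C3 α-bromo boronic ester of diol 10 (C3 R, C4 S): boron and bromine on C3, both aryl groups on C4 | Br[C@H](B2O[C@@H](C8CCCCC8)[C@H](C8CCCCC8)O2)[C@@H](c4c(OCc9ccccc9)cc5c(c4OCc9ccccc9)C[C@H](OCc9ccccc9)[C@@H](c6cc(OCc9ccccc9)c(OCc9ccccc9)c(OCc9ccccc9)c6)O5)c3c(Cl)cc(OCc9ccccc9)cc3OCc9ccccc9 | intermediate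
20 | C3 α-(4-methoxybenzyloxy) boronic ester of diol 10 (C3 S, C4 S), precursor of the key step | COc1ccc(CO[C@@H](B2O[C@@H](C8CCCCC8)[C@H](C8CCCCC8)O2)[C@@H](c4c(OCc9ccccc9)cc5c(c4OCc9ccccc9)C[C@H](OCc9ccccc9)[C@@H](c6cc(OCc9ccccc9)c(OCc9ccccc9)c(OCc9ccccc9)c6)O5)c3c(Cl)cc(OCc9ccccc9)cc3OCc9ccccc9)cc1 | intermediate
21 | 5-bromo-1,2,3-trimethoxybenzene | COc1cc(Br)cc(OC)c1OC | starting material
22 | 5-bromobenzene-1,2,3-triol | Oc1cc(Br)cc(O)c1O | intermediate
23 | 5-bromo-1,2,3-tris(benzyloxy)benzene | Brc1cc(OCc9ccccc9)c(OCc9ccccc9)c(OCc9ccccc9)c1 | intermediate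
24 | dichloromethane | ClCCl | starting material
25 | dichloromethyllithium | [Li]C(Cl)Cl | intermediate
26 | C2 α-chloro boronic ester of diol 10 (C2 R, C3 R, C4 S) with 4-methoxybenzyloxy on C3 | COc1ccc(CO[C@@H]([C@@H](B2O[C@@H](C8CCCCC8)[C@H](C8CCCCC8)O2)Cl)[C@@H](c4c(OCc9ccccc9)cc5c(c4OCc9ccccc9)C[C@H](OCc9ccccc9)[C@@H](c6cc(OCc9ccccc9)c(OCc9ccccc9)c(OCc9ccccc9)c6)O5)c3c(Cl)cc(OCc9ccccc9)cc3OCc9ccccc9)cc1 | intermediate
27 | [3,4,5-tris(benzyloxy)phenyl]magnesium bromide | Br[Mg]c1cc(OCc9ccccc9)c(OCc9ccccc9)c(OCc9ccccc9)c1 | intermediate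
28 | C2 boronic ester of diol 10 with the full triad (C2 R, C3 S, C4 S), product of the key step | COc1ccc(CO[C@@H]([C@H](B2O[C@@H](C8CCCCC8)[C@H](C8CCCCC8)O2)c7cc(OCc9ccccc9)c(OCc9ccccc9)c(OCc9ccccc9)c7)[C@@H](c4c(OCc9ccccc9)cc5c(c4OCc9ccccc9)C[C@H](OCc9ccccc9)[C@@H](c6cc(OCc9ccccc9)c(OCc9ccccc9)c(OCc9ccccc9)c6)O5)c3c(Cl)cc(OCc9ccccc9)cc3OCc9ccccc9)cc1 | intermediate
29 | open-chain C2 alcohol (C2 R, C3 R, C4 S): C2 OH and ring B, C3 4-methoxybenzyloxy, C4 lower unit and chloroaryl | COc1ccc(CO[C@@H]([C@H](O)c7cc(OCc9ccccc9)c(OCc9ccccc9)c(OCc9ccccc9)c7)[C@@H](c4c(OCc9ccccc9)cc5c(c4OCc9ccccc9)C[C@H](OCc9ccccc9)[C@@H](c6cc(OCc9ccccc9)c(OCc9ccccc9)c(OCc9ccccc9)c6)O5)c3c(Cl)cc(OCc9ccccc9)cc3OCc9ccccc9)cc1 | intermediate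
30 | (2R,3R,4R)-3-O-(4-methoxybenzyl) undeca-O-benzyl epigallocatechin-(4→6)-gallocatechin | COc1ccc(CO[C@@H]2[C@@H](c4c(OCc9ccccc9)cc5c(c4OCc9ccccc9)C[C@H](OCc9ccccc9)[C@@H](c6cc(OCc9ccccc9)c(OCc9ccccc9)c(OCc9ccccc9)c6)O5)c3c(OCc9ccccc9)cc(OCc9ccccc9)cc3O[C@@H]2c7cc(OCc9ccccc9)c(OCc9ccccc9)c(OCc9ccccc9)c7)cc1 | intermediate
31 | (2R,3R,4R)-undeca-O-benzyl epigallocatechin-(4→6)-gallocatechin with free C3 hydroxyl | O[C@@H]2[C@@H](c4c(OCc9ccccc9)cc5c(c4OCc9ccccc9)C[C@H](OCc9ccccc9)[C@@H](c6cc(OCc9ccccc9)c(OCc9ccccc9)c(OCc9ccccc9)c6)O5)c3c(OCc9ccccc9)cc(OCc9ccccc9)cc3O[C@@H]2c7cc(OCc9ccccc9)c(OCc9ccccc9)c(OCc9ccccc9)c7 | intermediate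
32 | 3,4,5-tris(benzyloxy)benzoic acid | OC(=O)c1cc(OCc9ccccc9)c(OCc9ccccc9)c(OCc9ccccc9)c1 | starting material
33 | (2R,3R,4R)-tetradeca-O-benzyl epigallocatechin 3-O-gallate-(4→6)-gallocatechin | O=C(O[C@@H]2[C@@H](c4c(OCc9ccccc9)cc5c(c4OCc9ccccc9)C[C@H](OCc9ccccc9)[C@@H](c6cc(OCc9ccccc9)c(OCc9ccccc9)c(OCc9ccccc9)c6)O5)c3c(OCc9ccccc9)cc(OCc9ccccc9)cc3O[C@@H]2c7cc(OCc9ccccc9)c(OCc9ccccc9)c(OCc9ccccc9)c7)c1cc(OCc9ccccc9)c(OCc9ccccc9)c(OCc9ccccc9)c1 | intermediate
34 | (2R,3R,4S)-epigallocatechin 3-O-gallate-(4→6)-(2R,3S)-gallocatechin | O=C(O[C@@H]1[C@@H](c2c(O)cc3c(c2O)C[C@H](O)[C@@H](c2cc(O)c(O)c(O)c2)O3)c2c(O)cc(O)cc2O[C@@H]1c1cc(O)c(O)c(O)c1)c1cc(O)c(O)c(O)c1 | target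

## Step count and least certain steps

Total step count: 18. Longest linear sequence: 13 steps (steps 1–4, 8, 9, 10, 13–18).

**Step 13 (key step).** The migrating carbon C3 carries an oxygen and sits next to the very crowded C4. Migration may therefore be slow, so that the carbenoid decomposes or a ring oxygen of the boronic ester migrates instead. After the Grignard reagent has added, boron and the C3 alkoxy group may be lost by β-elimination before the aryl shift. A mismatch between the substrate's own bias and the diol could also lower the facial selectivity. The fallback sets out from 20 and returns at 29. Compound 20 would be homologated with chloromethyllithium (made in the flask from chloroiodomethane and n-BuLi, THF, −78 °C), a smaller carbenoid that creates no stereocentre, to give the one-carbon-extended boronic ester F1. Oxidation (H2O2, aq NaOH) would give the primary alcohol F2, and Dess–Martin periodinane with NaHCO3 the α-(4-methoxybenzyloxy) aldehyde F3. Addition of Grignard reagent 27 to F3 in the presence of MgBr2·OEt2 (CH2Cl2, −78 °C) should follow the Cram chelation model: magnesium bridges the carbonyl and ether oxygens and the aryl group enters opposite the bulky C4 substituent. This gives the 2,3-syn alcohol, which is 29. C2 is then set by carbonyl addition instead of a 1,2-metalate shift.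

**Step 8.** The intermediate 13 is a benzylic chloride on a trialkoxy-substituted ring. It may ionise, with loss of the configuration the diol has just set at C4. The second Grignard reagent, with two ortho substituents, may also add to boron or migrate too slowly. The fallback sets out from 5 and 8 and returns at 15. Grignard reagent 12 would be quenched with B(OMe)3 to the boronic acid F4 and esterified with 10 to the aryl boronic ester F5. Grignard reagent 14 and paraformaldehyde would give [2-chloro-4,6-bis(benzyloxy)phenyl]methanol F6, converted with N,N-diisopropylcarbamoyl chloride and NaH into the carbamate F7. Deprotonation of F7 (s-BuLi, TMEDA, Et2O, −78 °C) would give the lithiated carbamate F8, which adds to boron of F5. On warming, the lower-unit aryl group shifts from boron to carbon and expels the carbamate (lithiation–borylation). The leaving group then sits next to the less electron-rich ring A aryl and no trialkoxybenzyl chloride is formed. C4 would be set in the borylation of a configurationally labile benzyllithium, not by a choice between two chlorides, so 15 would be expected together with its C4 epimer F9 and would be separated from it by chromatography.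

**Step 10.** The boron of 16 is shielded by two ortho-disubstituted aryl groups, so capture of the short-lived carbenoid may be incomplete, and the amide base may instead remove the doubly benzylic C4–H next to boron. Bromide 19 may lose its C3 configuration through exchange with free bromide before the alkoxide arrives. In the second stage the alkoxide may act as a base toward the C4–H of 19 (loss of HBr to an alkenyl boronic ester) instead of adding to boron and migrating. The fallback sets out from 16 and returns at 20. [(4-Methoxybenzyl)oxy]methyl phenyl sulfide F10 (from 4-methoxybenzyl alcohol, NaH and chloromethyl phenyl sulfide) would be lithiated (s-BuLi, THF, −78 °C) to the α-lithio sulfide F11 and added to 16. HgCl2 would then remove the thiolate from the borate and trigger migration of C4 to the oxygen-bearing carbon. The C3 oxygen arrives on the carbenoid carbon and no alkoxide meets a halide. With only one leaving group the diol cannot choose, so 20 would form together with its C3 epimer F12 and would be separated by chromatography.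

**Step 15.** Oxidative addition into an electron-rich aryl chloride beside the bulky C4 may be slow. The palladium alkoxide of the benzylic C2 carbinol may undergo β-hydride elimination, which oxidises C2 to the ketone and reduces the arene. The fallback sets out from 29 and returns at 30. Excess lithium 2,2,6,6-tetramethylpiperidide (THF, −78 → 0 °C) would first deprotonate the hydroxyl and then the ring A CH between chlorine and benzyloxy group. Loss of LiCl gives the aryne F13. The C2 alkoxide adds to the aryne carbon that carried chlorine, which closes the six-membered ring and places the negative charge ortho to the benzyloxy group; protonation gives 30. The C2–O bond is again untouched, so the configuration is retained without a transition metal.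

## Further compounds

F1 | step 13 | one-carbon-homologated boronic ester of diol 10 (CH2–B on C3) | COc1ccc(CO[C@@H](CB2O[C@@H](C8CCCCC8)[C@H](C8CCCCC8)O2)[C@@H](c4c(OCc9ccccc9)cc5c(c4OCc9ccccc9)C[C@H](OCc9ccccc9)[C@@H](c6cc(OCc9ccccc9)c(OCc9ccccc9)c(OCc9ccccc9)c6)O5)c3c(Cl)cc(OCc9ccccc9)cc3OCc9ccccc9)cc1
F2 | step 13 | primary alcohol from F1 | COc1ccc(CO[C@@H](CO)[C@@H](c4c(OCc9ccccc9)cc5c(c4OCc9ccccc9)C[C@H](OCc9ccccc9)[C@@H](c6cc(OCc9ccccc9)c(OCc9ccccc9)c(OCc9ccccc9)c6)O5)c3c(Cl)cc(OCc9ccccc9)cc3OCc9ccccc9)cc1
F3 | step 13 | α-(4-methoxybenzyloxy) aldehyde | COc1ccc(CO[C@@H](C=O)[C@@H](c4c(OCc9ccccc9)cc5c(c4OCc9ccccc9)C[C@H](OCc9ccccc9)[C@@H](c6cc(OCc9ccccc9)c(OCc9ccccc9)c(OCc9ccccc9)c6)O5)c3c(Cl)cc(OCc9ccccc9)cc3OCc9ccccc9)cc1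
F4 | step 8 | (hexa-O-benzyl-8-bromogallocatechin-6-yl)boronic acid | OB(O)c4c(OCc9ccccc9)c(Br)c5c(c4OCc9ccccc9)C[C@H](OCc9ccccc9)[C@@H](c6cc(OCc9ccccc9)c(OCc9ccccc9)c(OCc9ccccc9)c6)O5
F5 | step 8 | (4S,5S)-4,5-dicyclohexyl-2-(hexa-O-benzyl-8-bromogallocatechin-6-yl)-1,3,2-dioxaborolane | B2(O[C@@H](C8CCCCC8)[C@H](C8CCCCC8)O2)c4c(OCc9ccccc9)c(Br)c5c(c4OCc9ccccc9)C[C@H](OCc9ccccc9)[C@@H](c6cc(OCc9ccccc9)c(OCc9ccccc9)c(OCc9ccccc9)c6)O5
F6 | step 8 | [2-chloro-4,6-bis(benzyloxy)phenyl]methanol | OCc1c(Cl)cc(OCc9ccccc9)cc1OCc9ccccc9
F7 | step 8 | 2-chloro-4,6-bis(benzyloxy)benzyl N,N-diisopropylcarbamate | CC(C)N(C(C)C)C(=O)OCc1c(Cl)cc(OCc9ccccc9)cc1OCc9ccccc9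
F8 | step 8 | α-lithiated carbamate from F7 | [Li]C(OC(=O)N(C(C)C)C(C)C)c1c(Cl)cc(OCc9ccccc9)cc1OCc9ccccc9
F9 | step 8 | C4 epimer of 15 | B2(O[C@@H](C8CCCCC8)[C@H](C8CCCCC8)O2)[C@H](c4c(OCc9ccccc9)c(Br)c5c(c4OCc9ccccc9)C[C@H](OCc9ccccc9)[C@@H](c6cc(OCc9ccccc9)c(OCc9ccccc9)c(OCc9ccccc9)c6)O5)c3c(Cl)cc(OCc9ccccc9)cc3OCc9ccccc9
F10 | step 10 | [(4-methoxybenzyl)oxy]methyl phenyl sulfide | COc1ccc(COCSc2ccccc2)cc1
F11 | step 10 | lithiated F10 | [Li]C(OCc1ccc(OC)cc1)Sc1ccccc1
F12 | step 10 | C3 epimer of 20 | COc1ccc(CO[C@H](B2O[C@@H](C8CCCCC8)[C@H](C8CCCCC8)O2)[C@@H](c4c(OCc9ccccc9)cc5c(c4OCc9ccccc9)C[C@H](OCc9ccccc9)[C@@H](c6cc(OCc9ccccc9)c(OCc9ccccc9)c(OCc9ccccc9)c6)O5)c3c(Cl)cc(OCc9ccccc9)cc3OCc9ccccc9)cc1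
F13 | step 15 | ring A aryne formed from 29 by loss of HCl | COc1ccc(CO[C@@H]([C@H](O)c7cc(OCc9ccccc9)c(OCc9ccccc9)c(OCc9ccccc9)c7)[C@@H](c4c(OCc9ccccc9)cc5c(c4OCc9ccccc9)C[C@H](OCc9ccccc9)[C@@H](c6cc(OCc9ccccc9)c(OCc9ccccc9)c(OCc9ccccc9)c6)O5)C3=C(OCc9ccccc9)C=C(OCc9ccccc9)C#C3)cc1
A1 | alternative 1 | trideca-O-benzyl target with free C3' hydroxyl | O=C(O[C@@H]1[C@@H](c2c(OCc9ccccc9)cc3c(c2OCc9ccccc9)C[C@H](O)[C@@H](c2cc(OCc9ccccc9)c(OCc9ccccc9)c(OCc9ccccc9)c2)O3)c2c(OCc9ccccc9)cc(OCc9ccccc9)cc2O[C@@H]1c1cc(OCc9ccccc9)c(OCc9ccccc9)c(OCc9ccccc9)c1)c1cc(OCc9ccccc9)c(OCc9ccccc9)c(OCc9ccccc9)c1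
A2 | alternative 1 | epoxy phenol: galloylated upper unit on an open lower unit with trans epoxide and one free phenol | O=C(O[C@@H]2[C@@H](c4c(OCc9ccccc9)cc(O)c(c4OCc9ccccc9)C[C@@H]5O[C@H]5c6cc(OCc9ccccc9)c(OCc9ccccc9)c(OCc9ccccc9)c6)c3c(OCc9ccccc9)cc(OCc9ccccc9)cc3O[C@@H]2c7cc(OCc9ccccc9)c(OCc9ccccc9)c(OCc9ccccc9)c7)c1cc(OCc9ccccc9)c(OCc9ccccc9)c(OCc9ccccc9)c1
A3 | alternative 2 | 4→6 dimer with 5'-OH, 7'-OTIPS and 3-OTBS | CC(C)(C)[Si](C)(C)O[C@@H]1[C@@H](c2c(O[Si](C(C)C)(C(C)C)C(C)C)cc3c(c2O)C[C@H](OCc9ccccc9)[C@@H](c2cc(OCc9ccccc9)c(OCc9ccccc9)c(OCc9ccccc9)c2)O3)c2c(OCc9ccccc9)cc(OCc9ccccc9)cc2O[C@@H]1c1cc(OCc9ccccc9)c(OCc9ccccc9)c(OCc9ccccc9)c1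
A4 | alternative 2 | upper flavan with a triisopropylsiloxyethynyl group at C4 and 3-OTBS | CC(C)(C)[Si](C)(C)O[C@@H]1[C@@H](C#CO[Si](C(C)C)(C(C)C)C(C)C)c2c(OCc9ccccc9)cc(OCc9ccccc9)cc2O[C@@H]1c1cc(OCc9ccccc9)c(OCc9ccccc9)c(OCc9ccccc9)c1
A5 | alternative 2 | dihydropyranyl diazoketone carrying the lower ring C stereocentres | [N-]=[N+]=CC(=O)C1=CC[C@H](OCc9ccccc9)[C@@H](c2cc(OCc9ccccc9)c(OCc9ccccc9)c(OCc9ccccc9)c2)O1
A6 | alternative 3 | 3-O-TIPS undeca-O-benzyl 4→6 dimer lacking the gallate | CC(C)[Si](C(C)C)(C(C)C)O[C@@H]1[C@@H](c2c(OCc9ccccc9)cc3c(c2OCc9ccccc9)C[C@H](OCc9ccccc9)[C@@H](c2cc(OCc9ccccc9)c(OCc9ccccc9)c(OCc9ccccc9)c2)O3)c2c(OCc9ccccc9)cc(OCc9ccccc9)cc2O[C@@H]1c1cc(OCc9ccccc9)c(OCc9ccccc9)c(OCc9ccccc9)c1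
A7 | alternative 3 | open-chain chloro alcohol with 3-O-TIPS | CC(C)[Si](C(C)C)(C(C)C)O[C@@H]([C@H](O)c7cc(OCc9ccccc9)c(OCc9ccccc9)c(OCc9ccccc9)c7)[C@@H](c4c(OCc9ccccc9)cc5c(c4OCc9ccccc9)C[C@H](OCc9ccccc9)[C@@H](c6cc(OCc9ccccc9)c(OCc9ccccc9)c(OCc9ccccc9)c6)O5)c3c(Cl)cc(OCc9ccccc9)cc3OCc9ccccc9
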